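Free catalyst carries substrate round its cycle and releases target, and each round spends one reagent. Added ligand holds some catalyst aside as idle complex.

| flask | substrate | reagent | free catalyst | added ligand | remark | time |
|---|---|---|---|---|---|---|
| summer | 1.3 M | 1.23 M | 2.2 mM | 1.1 mM | run made earlier |  |
| dusk | 1.3 M | 1.23 M | 9.3 mM | 1.1 mM | run made earlier |  |
| larch | 1.3 M | 1.23 M | 1.5 mM | 1.1 mM |  | 3.0 h |
| cedar | 1.3 M | 1.23 M | 2.5 mM | 1.1 mM |  | 3.0 h |
| birch | 1.3 M | 1.23 M | 4.0 mM | 1.1 mM |  | 3.0 h |
| maple | 1.3 M | 1.23 M | 6.0 mM | 1.1 mM |  | 3.0 h |

| summer: time / h | summer: target / % | dusk: time / h | dusk: target / % |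
|---|---|---|---|
| 0.833 | 44 | 0.833 | 91 |
| 1.50 | 63 | 1.50 | 94 |
| 2.50 | 79 | 2.50 | 97 |
| 3.00 | 86 | 3.00 | 95 |

(each reading ± 2 percentage points)

* amount of target at the end, in percent of the substrate charged for larch, cedar, birch, maple, in this order
* the course of these numbers from the first flask to the last (rises all the way / falls all the way / hardly changes / rises, then falls / falls, then rises)

- candidate steps: reagent + catalyst intermediate B <-> catalyst intermediate C; free catalyst + added ligand <-> idle complex; substrate + free catalyst <-> catalyst intermediate A; catalyst intermediate D <-> free catalyst + target; catalyst intermediate A -> catalyst intermediate B; catalyst intermediate C -> released group + catalyst intermediate D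
- "hardly changes" means that all values lie within two and a half points (for a concentration: within two and a half percent of the largest)

1. The level comes first. Reagent is the limiting reagent, charged below substrate, so I expect the target curve to run into a ceiling of 94.6 % of the substrate charged. The last dusk reading, 95 %, stands there.

2. The closing rate is the pseudo-first-order constant with which the gap to that ceiling shrinks. The summer reading at 1.50 h gives it as 0.731 /h.

3. So on this reckoning the summer curve starts with a slope of 0.692 /h in fractions of the charge. Its gap halves every 0.948 h, and that bends the curve.

4. I scale the closing rate with the catalyst charge. The first dusk reading gives 3.92 /h, a ratio of 5.36 for a charge ratio of 4.23. That reading is crude, though: its gap is 3.6 percentage points against a scatter of 2 points.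

5. At 3.0 h my scaling gives 73.4 % for larch, 86.8 % for cedar, 92.9 % for birch and 94.4 % for maple. My row keeps rising, but its knee comes before birch, whose reckoned gap of 1.7 points lies under the scatter.

The forecast says 70 %, 87.5 %, 93.5 % and 94.5 %, and rises all the way, holding that “the added ligand removes some catalyst”. Its larch stands below mine, and its birch above mine.

The flask gives 73.5 % for larch, 88.6 % for cedar, 94.4 % for birch and 94.6 % for maple; the course rises all the way. Maple ends at the ceiling, with 0 % of its reagent left.

    reagent + catalyst intermediate B ⇌ catalyst intermediate C (K = 39.0 /M, k = 21.0 /M/min)
    free catalyst + added ligand ⇌ idle complex, settled at all times (K = 290 /M)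
    substrate + free catalyst ⇌ catalyst intermediate A (K = 0.270 /M, k = 41.0 /M/min)
    catalyst intermediate D ⇌ free catalyst + target (K = 1.20 M, k = 1100 /min)
    catalyst intermediate A → catalyst intermediate B (k = 110 /min)
    catalyst intermediate C → released group + catalyst intermediate D (k = 19.0 /min)

Put back through the closing rate, the larch end gives 0.500 /h, and the scaled value for larch is 0.498 /h. The cedar end gives 0.919 /h, against a scaled 0.830 /h.

All runs were generated by integration from invented constants, and the scatter is random.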